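Everything rests on disconnecting the 3(2H)-furanone (O–C3=C2–C1(=O)–C10, germacrane numbering) at C3, which is supplied by carbon monoxide. The precursor is an open-chain trans-α-methylene-γ-butyrolactone carrying a (Z)-vinyl iodide (C4) and a tertiary ethynyl carbinol (C10–C1≡C2). One palladium-catalysed operation carbonylates C4 and joins the acyl carbon to C2, closing the ten-membered carbocycle as a γ-hydroxy ynone. Hydration at C1 then lets the C10 hydroxyl add transannularly to C3, closing the furanone last. The step exploits the 1,3-relationship between O10 and C3 across the C1–C10 ring and the Z geometry of C4=C5.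

Key step: step 9

Remark: germacrane numbering is used throughout (C1–C10 carbocycle, C11–C13 methylene lactone, C14 methyl, C15 CH2O); the antipodes of the chiral catalysts in steps 1 and 3 are assumed to be those that give the configurations drawn.

Step 1
Reactants: 1 but-3-yn-2-one; 2 allyldiisopropoxyborane
Product: 3 (3R)-3-methylhex-5-en-1-yn-3-ol
Conditions: (S)-3,3′-Br2-BINOL (15 mol %), PhCF3/PhMe, −35 °C; then H2O
Reagents that add atoms: none
Why: Chiral-diol-catalysed asymmetric allylboration of a ketone, in which exchange of an isopropoxy group for the BINOL gives a chiral allylboronate that adds through a closed chair transition state, distinguishing methyl from the slim ethynyl group and setting C10 as R.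

Step 2
Reactants: 3 (3R)-3-methylhex-5-en-1-yn-3-ol
Product: 5 (3R)-3-hydroxy-3-methylpent-4-ynal, via secondary ozonide 4 (not isolated)
Conditions: O3, CH2Cl2, −78 °C (Sudan III end point); then PPh3, −78 °C to rt; used crude
Reagents that add atoms: ozone [O-][O+]=O
Why: Ozonolysis with reductive work-up, in which the terminal alkene should react far faster than the alkyne and the tertiary carbinol is not touched.

Step 3
Reactants: 5 (3R)-3-hydroxy-3-methylpent-4-ynal; 6 ethyl 2-(bromomethyl)prop-2-enoate
Product: 8 (5R)-5-[(2R)-2-hydroxy-2-methylbut-3-yn-1-yl]-3-methylideneoxolan-2-one, via silyl ether 7 (not isolated)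
Conditions: CrCl2 (10 mol %), chiral carbazole-bis(oxazoline) ligand (12 mol %), Mn, TMSCl, iPr2NEt, THF, rt; then 1 M HCl, THF
Reagents that add atoms: none
Why: Chromium-catalysed enantioselective Nozaki–Hiyama–Kishi-type 2-(alkoxycarbonyl)allylation, in which the ligand sphere on chromium selects the aldehyde face and sets C8 by reagent control (the remote C10 centre has little say), and acid then cleaves the silyl ether with lactonisation.

Step 4
Reactants: 8 (5R)-5-[(2R)-2-hydroxy-2-methylbut-3-yn-1-yl]-3-methylideneoxolan-2-one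
Product: 9 (5S)-3-(bromomethyl)-5-[(2R)-2-hydroxy-2-methylbut-3-yn-1-yl]furan-2(5H)-one
Conditions: NBS (1.05 equiv), AIBN (5 mol %), PhCF3, 80 °C
Reagents that add atoms: N-bromosuccinimide O=C1CCC(=O)N1Br
Why: Wohl–Ziegler bromination with allylic transposition, in which hydrogen abstraction at the ring CH2 (C7) gives an allyl radical that takes bromine at its primary terminus to give the conjugated butenolide; no stereocentre is touched (the label at C8 changes only through CIP priorities).

Step 5
Reactants: 10 4-[(tert-butyldimethylsilyl)oxy]but-2-yn-1-ol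
Product: 12 (2Z)-4-[(tert-butyldimethylsilyl)oxy]-3-iodobut-2-en-1-ol, via cyclic vinylalanate 11 (not isolated)
Conditions: Red-Al, THF, 0 °C; then I2, THF, −78 °C
Reagents that add atoms: iodine II
Why: Hydroxyl-directed trans-hydroalumination of the propargylic alcohol places aluminium on the distal alkyne carbon cis to the carbinol and iodinolysis with retention gives the Z vinyl iodide, the low temperature suppressing loss of the silyloxy group to an allene.

Step 6
Reactants: 12 (2Z)-4-[(tert-butyldimethylsilyl)oxy]-3-iodobut-2-en-1-ol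
Product: 13 (2Z)-4-[(tert-butyldimethylsilyl)oxy]-3-iodobut-2-enal
Conditions: MnO2, CH2Cl2, rt, dark; used at once
Reagents that add atoms: none
Why: Manganese dioxide oxidation of the allylic alcohol under neutral conditions, which should keep the Z geometry.

Step 7
Reactants: 9 (5S)-3-(bromomethyl)-5-[(2R)-2-hydroxy-2-methylbut-3-yn-1-yl]furan-2(5H)-one; 13 (2Z)-4-[(tert-butyldimethylsilyl)oxy]-3-iodobut-2-enal
Product: 15 (4S,5S)-4-[(1S,2Z)-4-[(tert-butyldimethylsilyl)oxy]-1-hydroxy-3-iodobut-2-en-1-yl]-5-[(2R)-2-hydroxy-2-methylbut-3-yn-1-yl]-3-methylideneoxolan-2-one, via allylzinc bromide 14 (not isolated)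
Conditions: Zn dust, THF/sat. aq. NH4Cl, 0 °C to rt
Reagents that add atoms: none
Why: Zinc-mediated Barbier allylation, in which the allylzinc adds through its γ-carbon (C7) anti to the C8 side chain (trans lactone) via a chair transition state with the enal residue equatorial; the ring-fixed E-type allyl geometry should give the anti adduct, the C6 epimer of the target, which step 8 inverts.

Step 8
Reactants: 15 (Barbier adduct); 16 angelic acid
Product: 17 (1R,2Z)-4-[(tert-butyldimethylsilyl)oxy]-1-[(2S,3R)-2-[(2R)-2-hydroxy-2-methylbut-3-yn-1-yl]-4-methylidene-5-oxooxolan-3-yl]-3-iodobut-2-en-1-yl (2Z)-2-methylbut-2-enoate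
Conditions: PPh3, DIAD, toluene, 0 °C to rt
Reagents that add atoms: none
Why: Mitsunobu esterification, in which SN2 displacement of the phosphorus-activated allylic hydroxyl by angelate inverts C6 to the target configuration under neutral conditions that should spare the Z geometry of the angelate, while the tertiary C10 hydroxyl does not react.

Step 9
Reactants: 17 (angelate with vinyl iodide and ethynyl carbinol)
Product: 20 15-O-TBS ether of the target, via ten-membered ynone 18 (not isolated), via ten-membered 1,3-diketone 19 (not isolated)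
Conditions: Pd(PPh3)2Cl2 (10 mol %), CuI (5 mol %), Et3N, CO (1 atm), THF, 25 °C, syringe-pump addition of 17 to 1 mM; then H2O (50 equiv), 50 °C
Reagents that add atoms: carbon monoxide [C-]#[O+]; water O
Why: Proposed new method: Pd(0) inserts into the C4–I bond, CO insertion gives the C3 acylpalladium, and transmetalation of the C2 acetylide (CuI/Et3N) with reductive elimination closes the ten-membered carbocycle as γ-hydroxy ynone 18; after water is added, amine-mediated conjugate hydration at C1 gives 1,3-diketone 19, whose C3 carbonyl is attacked by the C10 hydroxyl, and dehydration gives the 3(2H)-furanone. The closest known reaction types are the three-component palladium-catalysed coupling of organic halides, CO and tertiary ethynyl carbinols to 3(2H)-furanones and carbonylative cross-coupling macrocyclisation (carbonylative Stille); the intramolecular medium-ring version is the untested part. The carbocycle closes by acyl–alkynyl reductive elimination (the CO-free coupling would need a nine-membered enyne and should not compete), and the furanone closes by transannular 5-exo-trig attack of O10 on C3 followed by loss of water. No stereocentre is formed: C6, C7, C8 and C10 are spectators, and the Z geometry of C4=C5, which holds C3 cis to C6, is retained. The step needs ring closure over oligomerisation (slow addition at high dilution; the Z olefin and the trans-lactone turn bring the chain ends together), alkynylation of the acylpalladium over its insertion into the C11=C13 acrylate (copper acetylide, 25 °C, CO-saturated solution) and over O-acylation (C15 is silylated, and the tertiary hydroxyl could only give a nine-membered lactone). Water is withheld until the iodide is consumed so that hydroxycarbonylation cannot intercept the acylpalladium.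

Step 10
Reactants: 20 15-O-TBS ether of the target
Product: 21 CNP0176514.1
Conditions: HF·pyridine, pyridine/THF, 0 °C
Reagents that add atoms: none
Why: Buffered fluoride cleavage of the primary silyl ether, which should leave the angelate, the methylene lactone and the furanone intact.

Compound list

1 | but-3-yn-2-one | CC(=O)C#C | starting material
2 | allyldiisopropoxyborane (diisopropyl allylboronate) | C=CCB(OC(C)C)OC(C)C | starting material
3 | (3R)-3-methylhex-5-en-1-yn-3-ol | C#C[C@](C)(O)CC=C | intermediate
4 | (2R)-2-methyl-1-(1,2,4-trioxolan-3-yl)but-3-yn-2-ol (secondary ozonide, trioxolane carbon unassigned) | C#C[C@](C)(O)CC1OCOO1 | intermediate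
5 | (3R)-3-hydroxy-3-methylpent-4-ynal | C#C[C@](C)(O)CC=O | intermediate
6 | ethyl 2-(bromomethyl)prop-2-enoate | C=C(CBr)C(=O)OCC | starting material
7 | ethyl (4R,6R)-6-hydroxy-6-methyl-2-methylidene-4-[(trimethylsilyl)oxy]oct-7-ynoate | C=C(C[C@@H](O[Si](C)(C)C)C[C@@](C)(O)C#C)C(=O)OCC | intermediate
8 | (5R)-5-[(2R)-2-hydroxy-2-methylbut-3-yn-1-yl]-3-methylideneoxolan-2-one | C=C1C(=O)O[C@@H](C[C@@](C)(O)C#C)C1 | intermediate
9 | (5S)-3-(bromomethyl)-5-[(2R)-2-hydroxy-2-methylbut-3-yn-1-yl]furan-2(5H)-one | O=C1O[C@@H](C[C@@](C)(O)C#C)C=C1CBr | intermediate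
10 | 4-[(tert-butyldimethylsilyl)oxy]but-2-yn-1-ol | OCC#CCO[Si](C)(C)C(C)(C)C | starting material
11 | sodium 2,2-bis(2-methoxyethoxy)-3-{[(tert-butyldimethylsilyl)oxy]methyl}-2,5-dihydro-1,2-oxaaluminol-2-uide (cyclic vinylalanate) | [Na+].COCCO[Al-]1(OCCOC)OCC=C1CO[Si](C)(C)C(C)(C)C | intermediate
12 | (2Z)-4-[(tert-butyldimethylsilyl)oxy]-3-iodobut-2-en-1-ol | OC/C=C(\I)CO[Si](C)(C)C(C)(C)C | intermediate
13 | (2Z)-4-[(tert-butyldimethylsilyl)oxy]-3-iodobut-2-enal | O=C/C=C(\I)CO[Si](C)(C)C(C)(C)C | intermediate
14 | {[(5S)-5-[(2R)-2-hydroxy-2-methylbut-3-yn-1-yl]-2-oxo-2,5-dihydrofuran-3-yl]methyl}zinc bromide | O=C1O[C@@H](C[C@@](C)(O)C#C)C=C1C[Zn]Br | intermediate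
15 | (4S,5S)-4-[(1S,2Z)-4-[(tert-butyldimethylsilyl)oxy]-1-hydroxy-3-iodobut-2-en-1-yl]-5-[(2R)-2-hydroxy-2-methylbut-3-yn-1-yl]-3-methylideneoxolan-2-one (trans lactone, C6 epimer of the target configuration) | C=C1C(=O)O[C@@H](C[C@@](C)(O)C#C)[C@@H]1[C@H](O)/C=C(\I)CO[Si](C)(C)C(C)(C)C | intermediate
16 | angelic acid, (2Z)-2-methylbut-2-enoic acid | C/C=C(/C)C(=O)O | starting material
17 | (1R,2Z)-4-[(tert-butyldimethylsilyl)oxy]-1-[(2S,3R)-2-[(2R)-2-hydroxy-2-methylbut-3-yn-1-yl]-4-methylidene-5-oxooxolan-3-yl]-3-iodobut-2-en-1-yl (2Z)-2-methylbut-2-enoate | C=C1C(=O)O[C@@H](C[C@@](C)(O)C#C)[C@@H]1[C@@H](OC(=O)/C(C)=C\C)/C=C(\I)CO[Si](C)(C)C(C)(C)C | intermediate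
18 | (4Z,6S,7R,8S,10R)-6-angeloyloxy-15-[(tert-butyldimethylsilyl)oxy]-10-hydroxy-3-oxogermacra-4,11(13)-dien-1-yn-12,8-olide (ten-membered ynone) | C=C1C(=O)O[C@H]2C[C@@](C)(O)C#CC(=O)/C(CO[Si](C)(C)C(C)(C)C)=C\[C@H](OC(=O)/C(C)=C\C)[C@H]12 | intermediate
19 | (4Z,6S,7R,8S,10R)-6-angeloyloxy-15-[(tert-butyldimethylsilyl)oxy]-10-hydroxy-1,3-dioxogermacra-4,11(13)-dien-12,8-olide (ten-membered 1,3-diketone) | C=C1C(=O)O[C@H]2C[C@@](C)(O)C(=O)CC(=O)/C(CO[Si](C)(C)C(C)(C)C)=C\[C@H](OC(=O)/C(C)=C\C)[C@H]12 | intermediate
20 | (4Z,6S,7R,8S,10R)-6-angeloyloxy-15-[(tert-butyldimethylsilyl)oxy]-1-oxo-3,10-epoxygermacra-2,4,11(13)-trien-12,8-olide (15-O-TBS ether of the target) | C=C1C(=O)O[C@H]2C[C@@]3(C)OC(=CC3=O)/C(CO[Si](C)(C)C(C)(C)C)=C\[C@H](OC(=O)/C(C)=C\C)[C@H]12 | intermediate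
21 | CNP0176514.1, (4Z,6S,7R,8S,10R)-6-angeloyloxy-15-hydroxy-1-oxo-3,10-epoxygermacra-2,4,11(13)-trien-12,8-olide | C=C1C(=O)O[C@H]2C[C@@]3(C)OC(=CC3=O)/C(CO)=C\[C@H](OC(=O)/C(C)=C\C)[C@H]12 | target

Total step count: 10. Longest linear sequence: 8 steps (steps 1–4, then 7–10, from but-3-yn-2-one); steps 5 and 6 form the second branch.

Steps most likely to fail

Step 9 (Proposed new method). The chain ends may fail to meet, so that oligomerisation wins, or the acylpalladium may be consumed by insertion into the C11=C13 acrylate or by premature hydrolysis. The fallback uses known chemistry, sets out from 17 and returns at 20. The terminal alkyne of 17 is stannylated (Bu3SnOMe, THF, 60 °C) to the alkynylstannane F1. A carbonylative Stille macrocyclisation (Pd(PPh3)4, CO 3 atm, THF, 50 °C, high dilution), a cross-coupling manifold with precedent for strained medium-ring enones, should then close the carbocycle to ynone 18, which is isolated this time. The γ-hydroxy ynone is finally isomerised to furanone 20 by the known gold(I)-catalysed cyclisation ((p-CF3C6H4)3PAuCl/AgOTf, toluene, rt), which needs neither base nor added water.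

Step 8. Displacement at the hindered allylic carbinol may be slow, so that elimination, SN2′ attack, geometric isomerisation of the angelate or translactonisation of the free C6 hydroxyl takes over. The fallback sets out from 15 and returns at 17 by redox inversion and acylation with retention. Dess–Martin oxidation gives the enone F2. Reagent-controlled reduction ((S)-Me-CBS, catecholborane, −78 °C, the alkenyl group acting as the large substituent) should give the epimeric alcohol F3. F3 is then acylated with the mixed anhydride F4, made in the flask from 16, 2,4,6-trichlorobenzoyl chloride and Et3N (toluene, 80 °C), to give 17. Should the Barbier step deliver F3 directly, the acylation alone is used.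

Step 4. Radical bromination may be unselective, with a second bromination at C8 once the butenolide has formed, or bromine-atom addition to the alkyne. The fallback sets out from 8 and returns at 9 by ionic addition and elimination. Pyridinium tribromide (CH2Cl2, 0 °C, dark) should add across the electron-poor exocyclic alkene in preference to the alkyne, giving the dibromide F5. Et3N (0 °C) then removes HBr across C7–C11 to give 9.

Further compounds

F1 | step 9 | C2-tributylstannyl derivative of 17 (alkynylstannane) | C=C1C(=O)O[C@@H](C[C@@](C)(O)C#C[Sn](CCCC)(CCCC)CCCC)[C@@H]1[C@@H](OC(=O)/C(C)=C\C)/C=C(\I)CO[Si](C)(C)C(C)(C)C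
F2 | step 8 | (4R,5S)-4-[(2Z)-4-[(tert-butyldimethylsilyl)oxy]-3-iodobut-2-enoyl]-5-[(2R)-2-hydroxy-2-methylbut-3-yn-1-yl]-3-methylideneoxolan-2-one (enone) | C=C1C(=O)O[C@@H](C[C@@](C)(O)C#C)[C@@H]1C(=O)/C=C(\I)CO[Si](C)(C)C(C)(C)C
F3 | step 8 | (4S,5S)-4-[(1R,2Z)-4-[(tert-butyldimethylsilyl)oxy]-1-hydroxy-3-iodobut-2-en-1-yl]-5-[(2R)-2-hydroxy-2-methylbut-3-yn-1-yl]-3-methylideneoxolan-2-one (C6 epimer of 15) | C=C1C(=O)O[C@@H](C[C@@](C)(O)C#C)[C@@H]1[C@@H](O)/C=C(\I)CO[Si](C)(C)C(C)(C)C
F4 | step 8 | (2Z)-2-methylbut-2-enoic 2,4,6-trichlorobenzoic anhydride | C/C=C(/C)C(=O)OC(=O)c1c(Cl)cc(Cl)cc1Cl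
F5 | step 4 | (5S)-3-bromo-3-(bromomethyl)-5-[(2R)-2-hydroxy-2-methylbut-3-yn-1-yl]oxolan-2-one (C3 epimers) | O=C1O[C@@H](C[C@@](C)(O)C#C)CC1(Br)CBr
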